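## The problem

CNP0189103.0 is a diarylmethane: two hexasubstituted benzene rings share one CH2 group. Round ring A the substituents are butanoyl (A1), methyl (A2), the bridge (A3), methoxy (A4), methyl (A5) and hydroxy (A6). Round ring B they are the bridge (B1), OH (B2), methyl (B3), OH (B4), butanoyl (B5) and OH (B6). There is no stereocentre, so the task is purely positional: twelve ring positions must be filled without a statistical step, and of five phenolic oxygens exactly one (A4) must end as a methyl ether. That ether is the most exposed group in any end-game, because it sits between two ortho substituents, has no neighbouring carbonyl, and must outlast every dealkylation used elsewhere. The second weak point is the CH2 bridge between two electron-rich rings: acid can protonate the phloroglucinol carbon B1 and expel the ring A benzyl cation, and the free polyphenols are easily oxidised as phenoxides. Each aryl ketone is flanked by ortho oxygens, and this decides which neighbouring ethers can be cleaved with the help of the carbonyl and which cannot. The feature that invites a ring-forming key step is ring B before acylation: three meta oxygens (B2, B4, B6), carbon at B1 and B3, hydrogen at B5. This is the pattern formed when a 3-alkoxy-4-alkylcyclobutenone (C1→B2, C2→B5, C3→B6, C4→B1) takes up a 1-silyloxypropyne (→B3, B4), and it arrives with all three oxygens different.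

## Retrosynthesis

**30 ⇒ 29.** The last operation should only uncover oxygens. The O–CH3 bond at A6 and the O–CH(CH3)2 bond at B6 are cut, leading back to 29 with both ketones in place. A primary alkyl ether at B6 would be the easier choice, since the most accessible ynol ethers are primary. It is rejected because in 29 the B5 carbonyl is already engaged by the free B4 hydroxyl, so a B6 ether is the second ortho ether of that ketone and chelation-assisted cleavage would stop before it. A secondary alkyl ether is cleaved by ionisation and needs no carbonyl; the A6 methyl ether is the first ortho ether of the A1 ketone and goes by chelation. The A4 methyl ether qualifies for neither mechanism. The forward step needs a boron Lewis acid at low temperature that stops there.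

**29 ⇒ 28 + 2.** The B5–C(O) bond is cut. In 28, B5 is the only unsubstituted aromatic carbon in the molecule (ring A is hexasubstituted), it lies ortho to the free B4 hydroxyl and para to the B2 hydroxyl, so a Friedel–Crafts acylation has one possible site. Carrying the acyl group through the annulation would need a 2-acylcyclobutenone with no sound access. The forward step must use a Lewis acid mild enough to spare the bridge.

**28 ⇒ 27.** The O–Si bond at B4 is cut. Desilylation first gives the most nucleophilic ring and a B4 phenol that can deliver the acyl group to B5.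

**27 ⇒ 19 + 22.** Three ring B bonds are cut: B2–B3, B4–B5 and B1–B2. Ring B falls apart into cyclobutenone 19 and silyloxyalkyne 22. The neighbouring cut, CH2–B1 (benzylation of a preformed trioxygenated toluene), would need that ring with three differentiated oxygens; the annulation creates the differentiation itself (B2 free OH, B4 silyl ether, B6 isopropyl ether). The precursor is simpler by one aromatic ring. The forward reaction must fix the orientation of the alkyne.

**19 ⇒ 9 + 16.** The cyclobutenone bonds C1–C2 and C3–C4 are cut: a [2+2] cycloaddition of aldoketene 18 (from acid 9 through chloride 17) with isopropoxyacetylene 16. The terminal carbon of 16 must bond to the ketene carbonyl carbon, which places the alkoxy group at C3 and the arylmethyl group at C4. 16 goes back through the dichlorovinyl ether 13 to propan-2-ol 10 and trichloroethene 11.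

**22 ⇒ 20.** The O–Si bond and the C–O bond are cut: silylation of the ynolate 21 obtained by oxygenation of prop-1-ynyllithium 20.

**9 ⇒ 8 ⇒ 6.** The side chain is cut at the Cα–Cβ bond: two-carbon homologation of aldehyde 6 by Knoevenagel–Doebner condensation to 8 and hydrogenation. The ketone needs no protection.

**6 ⇒ 4 ⇒ 3 ⇒ 1 + 2.** Three aromatic substitutions on 2,5-dimethylresorcinol 1. C-acylation with 2 comes first, while the arene is symmetric and both free positions are equivalent. Methylation to 4 follows, then formylation at the last free position to give 6. No step has a regiochemical choice.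

## Roads not taken

**Alternative 1:** The two aryl–carbonyl bonds (A1–CO and B5–CO) are cut last. The fully assembled diarylmethane would be esterified to the tetrabutanoate A2 and irradiated; a photo-Fries shift moves the A6 ester to A1 and one ring B ester to B5 to give A1, and the two remaining esters are saponified.
- Merits: all butanoyl groups enter by simple esterification, no Lewis acid touches the bridge, ring B cannot go wrong (B5 is ortho to B4 and B6 and para to B2), and the route is clearly shorter than the thirteen steps proposed here.
- Weak points: each ring must undergo exactly one acyl shift in competition with radical-pair escape, which returns the free phenol. The o-hydroxyaryl ketone in A1 is a strong internal light filter, so the second shift runs in a solution that absorbs most of the light. The new butyrophenones carry γ-hydrogens and may fragment on further irradiation. A thermal Lewis-acid version would expose the bridge and the A4 ether to forcing conditions.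
- Before that, 1 has to be mono-methylated (a statistical step on a symmetric diol) and joined to ring B at A3 and not at A1, both of which are activated.
- Comparison: Alternative 1 wins on brevity and reagent simplicity. The chosen plan has no statistical step: the A1 acyl group is placed on a symmetric arene, A4 and A6 never compete, and the one late acylation goes to the only aromatic CH under ground-state conditions.

**Alternative 2:** Ring A is cut at A1–A2 and A4–A5. With alkoxide base the central carbon of the β-keto ester A4 adds to the 2-(arylmethyl)but-2-enoate A5 (Michael), and the ethyl-ketone enolate then closes onto the ester (Claisen) to give the cyclohexane-1,3-dione A3. Then follow dehydrogenation, methylation of the A4 oxygen, conversion of the A1 ester into the propyl ketone, hydrogenolysis of three benzyl ethers and acylation of ring B.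
- Merits: cheap condensation chemistry; ring B is brought in preformed. After aromatisation the A6 oxygen is hydrogen-bonded to the A1 carbonyl while A4 is free, so methylation of A4 alone is inherent. In this respect it is better than the chosen plan, which needs a deprotection to reach the same result.
- Weak points: A5 is an α,β-disubstituted acceptor, so conjugate addition is slow and reversible. A3 is two oxidation levels below the arene and fully substituted. The A1 ester must become a ketone at a di-ortho-substituted position. Ring B still needs the same late acylation, now after debenzylation.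
- Comparison: the chosen plan needs more steps before its ring-forming event, but the cascade delivers ring B aromatic, at the right oxidation level and with its oxygens differentiated, and ring A carries its ketone from the first step.

**Alternative 3:** Ring A is cut at A6–A1 and A2–A3. A Diels–Alder reaction of the 1,1,3-trioxygenated diene A8, which carries benzyl-protected ring B on its terminus, with the ynone A7 would give the phenol A6 after loss of one methoxy group as the alcohol.
- Merits: ring A appears in one step with the A1 ketone, the free A6 hydroxyl and the A4 methyl ether already in place, and the polarity of diene and ynone is matched. On this count it is more direct than the chosen route to ring A, which needs five steps and a final demethylation.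
- Weak points: A8 is substituted at C2 and C4, so a defined geometry and an s-cis conformation are hard to secure, and such silyl ketene acetals are fragile. A7 is an internal alkyne with a β-methyl group. The two must form a hexasubstituted benzene by joining two substituted termini in a bimolecular step, so forcing conditions are likely. A8 has to be made from a β-keto ester carrying ring B by two selective enol-ether formations, and ring B again needs hydrogenolysis and late acylation.
- Comparison: in the chosen plan the bimolecular event is a ketene [2+2] at an unhindered CH=C=O terminus, and the crowded ring is then closed by a unimolecular 6π electrocyclisation, a reaction type known for this substitution pattern.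

Key step: step 10

## Route

Remark: 1, 2, 10, 11 and 20 are taken as catalogue chemicals; the ynol ethers 16 and 22 are not and are made within the route.

Step 1
Reactants: 1 2,5-dimethylbenzene-1,3-diol (2,5-dimethylresorcinol); 2 butanoyl chloride
Product: 3 1-(2,4-dihydroxy-3,6-dimethylphenyl)butan-1-one
Conditions: AlCl3, PhNO2, 0 → 50 °C; then aq. HCl
Reagents that add atoms: none
Why: Friedel–Crafts C-acylation of a resorcinol; the two free positions of 1 are equivalent by symmetry, each ortho to one OH and para to the other, and the first acyl group deactivates the ring towards a second.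

Step 2
Reactants: 3 1-(2,4-dihydroxy-3,6-dimethylphenyl)butan-1-one
Product: 4 1-(2,4-dimethoxy-3,6-dimethylphenyl)butan-1-one
Conditions: MeI, K2CO3, DMF, 50 °C
Reagents that add atoms: iodomethane, CI
Why: Williamson O-methylation; warm DMF is used because the A6 hydroxyl is hydrogen-bonded to the ketone. Both phenols must be capped before the acid chloride and ketene stages.

Step 3
Reactants: 4 1-(2,4-dimethoxy-3,6-dimethylphenyl)butan-1-one
Product: 6 3-butanoyl-4,6-dimethoxy-2,5-dimethylbenzaldehyde, via α-chloro methyl ether 5 (not isolated)
Conditions: Cl2CHOMe, TiCl4, CH2Cl2, −20 → 0 °C; then H2O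
Reagents that add atoms: dichloro(methoxy)methane, COC(Cl)Cl; water, O
Why: Rieche formylation; the only free ring position (A3) is ortho to the A4 and para to the A6 methoxy group and only meta to the twisted acyl group. The α-chloro ether 5 is hydrolysed to the aldehyde on work-up.

Step 4
Reactants: 6 3-butanoyl-4,6-dimethoxy-2,5-dimethylbenzaldehyde
Product: 8 (2E)-3-(3-butanoyl-4,6-dimethoxy-2,5-dimethylphenyl)prop-2-enoic acid, via arylidenemalonic acid 7 (not isolated)
Conditions: CH2(CO2H)2, pyridine, piperidine (cat.), 95 °C
Reagents that add atoms: malonic acid, OC(=O)CC(=O)O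
Why: Knoevenagel–Doebner condensation; decarboxylation of 7 gives the E acid. The hindered, twisted aryl ketone is not a competing carbonyl partner under amine catalysis.

Step 5
Reactants: 8 (2E)-3-(3-butanoyl-4,6-dimethoxy-2,5-dimethylphenyl)prop-2-enoic acid
Product: 9 3-(3-butanoyl-4,6-dimethoxy-2,5-dimethylphenyl)propanoic acid
Conditions: H2 (1 atm), Pd/C (10% Pd on carbon), EtOAc, rt
Reagents that add atoms: none
Why: Heterogeneous hydrogenation of the cinnamic C=C; the di-ortho-substituted aryl ketone is hindered and out of conjugation and should survive at atmospheric pressure.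

Step 6
Reactants: 10 propan-2-ol; 11 trichloroethene
Product: 13 (E)-1,2-dichloro-1-(propan-2-yloxy)ethene, via dichloroethyne 12 (not isolated)
Conditions: KH, THF, 0 °C; then Cl2C=CHCl, −50 °C → rt
Reagents that add atoms: none
Why: Dehydrochlorination of trichloroethene by the alkoxide gives dichloroethyne in situ, to which the alkoxide adds; anti addition gives the E dichlorovinyl ether, the standard entry to alkoxyacetylenes.

Step 7
Reactants: 13 (E)-1,2-dichloro-1-(propan-2-yloxy)ethene
Product: 16 2-(ethynyloxy)propane (isopropoxyacetylene), via chloroalkynyl ether 14 (not isolated), via lithium alkoxyacetylide 15 (not isolated)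
Conditions: n-BuLi (2.2 equiv), Et2O, −78 → −40 °C; then H2O, −78 → 0 °C
Reagents that add atoms: none
Why: β-Elimination with the first equivalent of n-BuLi gives 14, chlorine–lithium exchange with the second gives 15, and protonation gives 16. The volatile ynol ether is dried and used as a titrated ethereal solution.

Step 8
Reactants: 9 3-(3-butanoyl-4,6-dimethoxy-2,5-dimethylphenyl)propanoic acid; 16 2-(ethynyloxy)propane
Product: 19 rac-4-[(3-butanoyl-4,6-dimethoxy-2,5-dimethylphenyl)methyl]-3-(propan-2-yloxy)cyclobut-2-en-1-one, via acid chloride 17 (not isolated), via aldoketene 18 (not isolated)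
Conditions: (COCl)2, DMF (cat.), CH2Cl2, rt; then 16 (3 equiv), Et3N, Et2O, 0 °C → rt, slow addition
Reagents that add atoms: none
Why: Ketene–ynol ether [2+2] cycloaddition; the nucleophilic terminal carbon of 16 bonds to the ketene carbonyl carbon, so the alkoxy group ends at C3 and the arylmethyl group at C4. Ring A has no free position, so 17 cannot close to an indanone. The C4 stereocentre forms racemic and is erased in step 10.

Step 9
Reactants: 20 prop-1-yn-1-yllithium
Product: 22 triisopropyl(prop-1-yn-1-yloxy)silane [1-(triisopropylsilyloxy)propyne], via lithium propynolate 21 (not isolated)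
Conditions: t-BuOOH, LiN(SiMe3)2, THF, −78 → 0 °C; then i-Pr3SiOTf, −78 °C → rt
Reagents that add atoms: tert-butyl hydroperoxide, CC(C)(C)OO; triisopropylsilyl trifluoromethanesulfonate, CC(C)[Si](OS(=O)(=O)C(F)(F)F)(C(C)C)C(C)C
Why: Electrophilic oxygenation of a lithium acetylide by lithium tert-butyl peroxide gives ynolate 21, which the hard silyl triflate traps on oxygen. The bulky triisopropylsilyl group retards rearrangement of the ynol ether to a silylketene.

Step 10
Reactants: 19 rac-4-[(3-butanoyl-4,6-dimethoxy-2,5-dimethylphenyl)methyl]-3-(propan-2-yloxy)cyclobut-2-en-1-one; 22 triisopropyl(prop-1-yn-1-yloxy)silane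
Product: 27 1-[3-({2-hydroxy-3-methyl-6-(propan-2-yloxy)-4-[(triisopropylsilyl)oxy]phenyl}methyl)-4,6-dimethoxy-2,5-dimethylphenyl]butan-1-one, via vinylketene 23 (not isolated), via 4-vinylcyclobutenone 24 (not isolated), via dienylketene 25 (not isolated), via cyclohexa-2,4-dienone 26 (not isolated)
Conditions: 22 (1.5 equiv), PhMe, 80 °C then 110 °C, sealed tube
Reagents that add atoms: none
Why: Danheiser benzannulation, a four-stage pericyclic cascade: thermal 4π ring opening of 19 gives vinylketene 23, whose ketene C=C adds 22 in a [2+2] cycloaddition to give 24; a second 4π opening gives dienylketene 25, and 6π electrocyclisation gives dienone 26, which tautomerises to phenol 27. The closest known reaction type is the benzannulation of 3-alkoxy- and 3-alkylcyclobutenones with trialkylsilyloxyalkynes to give resorcinol monosilyl ethers. Ring B is closed by the 6π electrocyclisation (B1–B2), after B2–B3 and B4–B5 have been made in the [2+2] step. No stereocentre survives: the racemic C4 centre of 19 and the sp3 centre of 26 are lost on ring opening and enolisation. The selectivity needed is the orientation of the [2+2] step. The methyl-bearing carbon of 22 is the nucleophilic terminus and bonds to the ketene carbonyl carbon, which puts methyl at B3 between the new phenol (B2) and the silyl ether (B4) and leaves B5 as the only CH. The carbon that carried the arylmethyl group in 19 becomes B1, so ring A and the bridge are passengers. An excess of 22 is used so that 23 is intercepted before it dimerises or acylates phenol already formed.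

Step 11
Reactants: 27 1-[3-({2-hydroxy-3-methyl-6-(propan-2-yloxy)-4-[(triisopropylsilyl)oxy]phenyl}methyl)-4,6-dimethoxy-2,5-dimethylphenyl]butan-1-one
Product: 28 1-[3-({2,4-dihydroxy-3-methyl-6-(propan-2-yloxy)phenyl}methyl)-4,6-dimethoxy-2,5-dimethylphenyl]butan-1-one
Conditions: Bu4NF, AcOH, THF, 0 °C
Reagents that add atoms: none
Why: Fluoride cleavage of an aryl silyl ether; the acetic acid buffer keeps the electron-rich resorcinol from standing as an oxidisable phenoxide. Alkyl ethers and the ketone are inert.

Step 12
Reactants: 28 1-[3-({2,4-dihydroxy-3-methyl-6-(propan-2-yloxy)phenyl}methyl)-4,6-dimethoxy-2,5-dimethylphenyl]butan-1-one; 2 butanoyl chloride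
Product: 29 1-[3-({3-butanoyl-4,6-dihydroxy-5-methyl-2-(propan-2-yloxy)phenyl}methyl)-4,6-dimethoxy-2,5-dimethylphenyl]butan-1-one
Conditions: TiCl4, CH2Cl2, −20 → 0 °C; then aq. HCl
Reagents that add atoms: none
Why: Titanium-mediated Friedel–Crafts acylation ortho to a phenol; B5 is the only unsubstituted aromatic carbon in the molecule and the titanium phenoxide at B4 delivers the acyl group to it. Any material that loses the isopropyl or the A6 methyl group under the Lewis acid converges on the same product in step 13.

Step 13
Reactants: 29 1-[3-({3-butanoyl-4,6-dihydroxy-5-methyl-2-(propan-2-yloxy)phenyl}methyl)-4,6-dimethoxy-2,5-dimethylphenyl]butan-1-one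
Product: 30 1-[3-({3-butanoyl-2,4,6-trihydroxy-5-methylphenyl}methyl)-6-hydroxy-4-methoxy-2,5-dimethylphenyl]butan-1-one (CNP0189103.0)
Conditions: BCl3, CH2Cl2, −78 → 0 °C; then MeOH, H2O
Reagents that add atoms: none
Why: Boron trichloride dealkylation by two mechanisms: the A6 methyl ether is cleaved through the chelate with the A1 ketone, and the secondary isopropyl ether is cleaved by ionisation without help from a carbonyl. The A4 methyl ether is neither secondary nor able to chelate and should persist at or below 0 °C; both rings are fully substituted, so no C-alkylation by the released alkyl groups is possible.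

## Compound list

1 | 2,5-dimethylbenzene-1,3-diol | Cc1cc(O)c(C)c(O)c1 | starting material
2 | butanoyl chloride | CCCC(=O)Cl | starting material
3 | 1-(2,4-dihydroxy-3,6-dimethylphenyl)butan-1-one | CCCC(=O)c1c(C)cc(O)c(C)c1O | intermediate
4 | 1-(2,4-dimethoxy-3,6-dimethylphenyl)butan-1-one | CCCC(=O)c1c(C)cc(OC)c(C)c1OC | intermediate
5 | 1-{3-[chloro(methoxy)methyl]-4,6-dimethoxy-2,5-dimethylphenyl}butan-1-one (racemic, not isolated) | CCCC(=O)c1c(C)c(C(Cl)OC)c(OC)c(C)c1OC | intermediate
6 | 3-butanoyl-4,6-dimethoxy-2,5-dimethylbenzaldehyde | CCCC(=O)c1c(C)c(C=O)c(OC)c(C)c1OC | intermediate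
7 | 2-[(3-butanoyl-4,6-dimethoxy-2,5-dimethylphenyl)methylidene]propanedioic acid (not isolated) | CCCC(=O)c1c(C)c(C=C(C(=O)O)C(=O)O)c(OC)c(C)c1OC | intermediate
8 | (2E)-3-(3-butanoyl-4,6-dimethoxy-2,5-dimethylphenyl)prop-2-enoic acid | CCCC(=O)c1c(C)c(/C=C/C(=O)O)c(OC)c(C)c1OC | intermediate
9 | 3-(3-butanoyl-4,6-dimethoxy-2,5-dimethylphenyl)propanoic acid | CCCC(=O)c1c(C)c(CCC(=O)O)c(OC)c(C)c1OC | intermediate
10 | propan-2-ol | CC(C)O | starting material
11 | trichloroethene | ClC=C(Cl)Cl | starting material
12 | dichloroethyne (not isolated) | ClC#CCl | intermediate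
13 | (E)-1,2-dichloro-1-(propan-2-yloxy)ethene | CC(C)O/C(Cl)=C\Cl | intermediate
14 | 1-chloro-2-(propan-2-yloxy)ethyne (not isolated) | CC(C)OC#CCl | intermediate
15 | lithium (propan-2-yloxy)ethynide (not isolated) | CC(C)OC#C[Li] | intermediate
16 | 2-(ethynyloxy)propane (isopropoxyacetylene) | CC(C)OC#C | intermediate
17 | 3-(3-butanoyl-4,6-dimethoxy-2,5-dimethylphenyl)propanoyl chloride (not isolated) | CCCC(=O)c1c(C)c(CCC(=O)Cl)c(OC)c(C)c1OC | intermediate
18 | 3-(3-butanoyl-4,6-dimethoxy-2,5-dimethylphenyl)prop-1-en-1-one (aldoketene, not isolated) | CCCC(=O)c1c(C)c(CC=C=O)c(OC)c(C)c1OC | intermediate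
19 | rac-4-[(3-butanoyl-4,6-dimethoxy-2,5-dimethylphenyl)methyl]-3-(propan-2-yloxy)cyclobut-2-en-1-one | O=C1C=C(OC(C)C)C1Cc1c(C)c(C(=O)CCC)c(OC)c(C)c1OC | intermediate
20 | prop-1-yn-1-yllithium | [Li]C#CC | starting material
21 | lithium prop-1-yn-1-olate (not isolated) | CC#CO[Li] | intermediate
22 | triisopropyl(prop-1-yn-1-yloxy)silane | CC#CO[Si](C(C)C)(C(C)C)C(C)C | intermediate
23 | 5-(3-butanoyl-4,6-dimethoxy-2,5-dimethylphenyl)-3-(propan-2-yloxy)penta-1,3-dien-1-one (vinylketene, alkene geometry not fixed, not isolated) | O=C=CC(OC(C)C)=CCc1c(C)c(C(=O)CCC)c(OC)c(C)c1OC | intermediate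
24 | 4-[3-(3-butanoyl-4,6-dimethoxy-2,5-dimethylphenyl)-1-(propan-2-yloxy)prop-1-en-1-yl]-2-methyl-3-[(triisopropylsilyl)oxy]cyclobut-2-en-1-one (racemic, not isolated) | O=C1C(C)=C(O[Si](C(C)C)(C(C)C)C(C)C)C1C(OC(C)C)=CCc1c(C)c(C(=O)CCC)c(OC)c(C)c1OC | intermediate
25 | 7-(3-butanoyl-4,6-dimethoxy-2,5-dimethylphenyl)-2-methyl-5-(propan-2-yloxy)-3-[(triisopropylsilyl)oxy]hepta-1,3,5-trien-1-one (dienylketene, not isolated) | O=C=C(C)C(O[Si](C(C)C)(C(C)C)C(C)C)=CC(OC(C)C)=CCc1c(C)c(C(=O)CCC)c(OC)c(C)c1OC | intermediate
26 | 6-[(3-butanoyl-4,6-dimethoxy-2,5-dimethylphenyl)methyl]-2-methyl-5-(propan-2-yloxy)-3-[(triisopropylsilyl)oxy]cyclohexa-2,4-dien-1-one (racemic, not isolated) | O=C1C(C)=C(O[Si](C(C)C)(C(C)C)C(C)C)C=C(OC(C)C)C1Cc1c(C)c(C(=O)CCC)c(OC)c(C)c1OC | intermediate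
27 | 1-[3-({2-hydroxy-3-methyl-6-(propan-2-yloxy)-4-[(triisopropylsilyl)oxy]phenyl}methyl)-4,6-dimethoxy-2,5-dimethylphenyl]butan-1-one | CC(C)Oc1cc(O[Si](C(C)C)(C(C)C)C(C)C)c(C)c(O)c1Cc1c(C)c(C(=O)CCC)c(OC)c(C)c1OC | intermediate
28 | 1-[3-({2,4-dihydroxy-3-methyl-6-(propan-2-yloxy)phenyl}methyl)-4,6-dimethoxy-2,5-dimethylphenyl]butan-1-one | CC(C)Oc1cc(O)c(C)c(O)c1Cc1c(C)c(C(=O)CCC)c(OC)c(C)c1OC | intermediate
29 | 1-[3-({3-butanoyl-4,6-dihydroxy-5-methyl-2-(propan-2-yloxy)phenyl}methyl)-4,6-dimethoxy-2,5-dimethylphenyl]butan-1-one | CCCC(=O)c1c(O)c(C)c(O)c(Cc2c(C)c(C(=O)CCC)c(OC)c(C)c2OC)c1OC(C)C | intermediate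
30 | 1-[3-({3-butanoyl-2,4,6-trihydroxy-5-methylphenyl}methyl)-6-hydroxy-4-methoxy-2,5-dimethylphenyl]butan-1-one | CCCC(=O)c1c(C)c(Cc2c(O)c(C)c(O)c(C(=O)CCC)c2O)c(OC)c(C)c1O | target

## Step count and risk

Total: 13 steps. Longest linear sequence: 10 steps (steps 1–5, 8, 10–13); steps 6–7 and step 9 are side branches.

**The key step, step 10.** Interception of vinylketene 23 may fail. The alkoxy-substituted ketene is electron-rich and can dimerise or acylate the phenol already formed faster than it adds 22. If the arylmethyl group rotates inward on ring opening, a 1,5-hydrogen shift from the benzylic CH2 can drain 23. At the upper temperature 22 can rearrange to a silylketene. The fallback gives up the annulation and joins two preformed rings: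
- Aldehyde 6 is reduced (NaBH4, MeOH, 0 °C) to the benzylic alcohol 1-[3-(hydroxymethyl)-4,6-dimethoxy-2,5-dimethylphenyl]butan-1-one F1.
- Commercial 2-methylbenzene-1,3,5-triol is C-acylated with 2 (AlCl3, PhNO2) to 1-(2,4,6-trihydroxy-3-methylphenyl)butan-1-one F2.
- Acid-promoted Friedel–Crafts benzylation of F2 with F1 (BF3·OEt2, dioxane) can occur only at the single free ring position and gives 1-[3-({3-butanoyl-2,4,6-trihydroxy-5-methylphenyl}methyl)-4,6-dimethoxy-2,5-dimethylphenyl]butan-1-one F3.
- F3 needs only the chelation-assisted A6 demethylation with BCl3 to reach 30.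

**Step 8.** Amine-induced dimerisation and oligomerisation of aldoketene 18 may outrun the cycloaddition, because the concentration of the volatile ynol ether 16 is hard to keep high. The fallback generates the same ketene without amine. Starting from 9, the chloride 17 is α-brominated (N-bromosuccinimide, HBr cat., dark) to racemic 2-bromo-3-(3-butanoyl-4,6-dimethoxy-2,5-dimethylphenyl)propanoyl chloride F4. Dehalogenation of F4 with zinc (Zn–Cu couple, Et2O) in the presence of 16 releases 18 slowly and returns to 19.

**Step 12.** Under Lewis acid and HCl, ring B may be protonated at B1 with loss of the ring A benzyl cation, which means bridge cleavage and scrambling. O-acylation of the hindered B2 phenol may also compete. The fallback replaces electrophilic substitution by an excited-state acyl shift. Starting from 28, the less hindered B4 hydroxyl is esterified (2, Et3N, CH2Cl2, −20 °C) to 4-[(3-butanoyl-4,6-dimethoxy-2,5-dimethylphenyl)methyl]-3-hydroxy-2-methyl-5-(propan-2-yloxy)phenyl butanoate F5. Irradiation (254 nm, MeCN) induces a photo-Fries shift to the only open ortho position, B5, and gives 29 without acid.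

**Step 13.** The isopropyl ether in 29 is flanked on both sides and sits on an acyl-deactivated ring, so its cleavage may be incomplete. The warming then needed may start to erode the A4 methyl ether. The fallback inverts the order. Starting from 28, where the isopropyl ether is on the electron-rich ring with one open ortho position, BCl3 at −78 → 0 °C removes it together with the chelated A6 methyl group to give 1-[6-hydroxy-4-methoxy-2,5-dimethyl-3-({2,4,6-trihydroxy-3-methylphenyl}methyl)phenyl]butan-1-one F6. Titanium-mediated C-acylation of F6 with 2 at B5 then gives 30 directly.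

## Further compounds

F1 | step 10 | 1-[3-(hydroxymethyl)-4,6-dimethoxy-2,5-dimethylphenyl]butan-1-one | CCCC(=O)c1c(C)c(CO)c(OC)c(C)c1OC
F2 | step 10 | 1-(2,4,6-trihydroxy-3-methylphenyl)butan-1-one | CCCC(=O)c1c(O)cc(O)c(C)c1O
F3 | step 10 | 1-[3-({3-butanoyl-2,4,6-trihydroxy-5-methylphenyl}methyl)-4,6-dimethoxy-2,5-dimethylphenyl]butan-1-one | CCCC(=O)c1c(C)c(Cc2c(O)c(C)c(O)c(C(=O)CCC)c2O)c(OC)c(C)c1OC
F4 | step 8 | rac-2-bromo-3-(3-butanoyl-4,6-dimethoxy-2,5-dimethylphenyl)propanoyl chloride | CCCC(=O)c1c(C)c(CC(Br)C(=O)Cl)c(OC)c(C)c1OC
F5 | step 12 | 4-[(3-butanoyl-4,6-dimethoxy-2,5-dimethylphenyl)methyl]-3-hydroxy-2-methyl-5-(propan-2-yloxy)phenyl butanoate | CCCC(=O)Oc1cc(OC(C)C)c(Cc2c(C)c(C(=O)CCC)c(OC)c(C)c2OC)c(O)c1C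
F6 | step 13 | 1-[6-hydroxy-4-methoxy-2,5-dimethyl-3-({2,4,6-trihydroxy-3-methylphenyl}methyl)phenyl]butan-1-one | CCCC(=O)c1c(C)c(Cc2c(O)c(C)c(O)cc2O)c(OC)c(C)c1O
A1 | alternative 1 | twofold Fries product: ring A as in the target (A1 butanoyl, A6 OH, A4 OMe); ring B with butanoyl at B5, free OH at B6 and butanoate esters at B2 and B4 | CCCC(=O)c1c(C)c(Cc2c(OC(=O)CCC)c(C)c(OC(=O)CCC)c(C(=O)CCC)c2O)c(OC)c(C)c1O
A2 | alternative 1 | 2-{[4-(butanoyloxy)-2-methoxy-3,6-dimethylphenyl]methyl}-4-methylbenzene-1,3,5-triyl tributanoate | CCCC(=O)Oc1cc(C)c(Cc2c(OC(=O)CCC)c(C)c(OC(=O)CCC)cc2OC(=O)CCC)c(OC)c1C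
A3 | alternative 2 | ethyl 3,6-dimethyl-2,4-dioxo-5-{[2,4,6-tris(benzyloxy)-3-methylphenyl]methyl}cyclohexane-1-carboxylate (diastereomer mixture) | CCOC(=O)C1C(C)C(Cc2c(OCc3ccccc3)cc(OCc3ccccc3)c(C)c2OCc2ccccc2)C(=O)C(C)C1=O
A4 | alternative 2 | ethyl 3-oxopentanoate | CCC(=O)CC(=O)OCC
A5 | alternative 2 | ethyl (2E)-2-{[2,4,6-tris(benzyloxy)-3-methylphenyl]methyl}but-2-enoate | CCOC(=O)/C(Cc1c(OCc2ccccc2)cc(OCc2ccccc2)c(C)c1OCc1ccccc1)=C/C
A6 | alternative 3 | 1-[6-hydroxy-4-methoxy-2,5-dimethyl-3-({2,4,6-tris(benzyloxy)-3-methylphenyl}methyl)phenyl]butan-1-one | CCCC(=O)c1c(C)c(Cc2c(OCc3ccccc3)cc(OCc3ccccc3)c(C)c2OCc2ccccc2)c(OC)c(C)c1O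
A7 | alternative 3 | hept-2-yn-4-one | CC#CC(=O)CCC
A8 | alternative 3 | ({1,3-dimethoxy-2-methyl-5-[2,4,6-tris(benzyloxy)-3-methylphenyl]penta-1,3-dien-1-yl}oxy)trimethylsilane (alkene geometry not fixed) | COC(O[Si](C)(C)C)=C(C)C(OC)=CCc1c(OCc2ccccc2)cc(OCc2ccccc2)c(C)c1OCc1ccccc1
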